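**Retrosynthetic overview**
1. The route rests on two adjacent ring B centres: C8 (H, methyl C17) and quaternary C9 (methyl C20, C11 chain), with the two methyls cis. Both are set in one enantioselective conjugate methylation of one enone arm of prochiral 4-methyl-4-(trichloromethyl)cyclohexadienone, anti to CCl3.
2. Ring B is the former p-cresol ring (Zincke–Suhl dearomatisation). A Wharton transposition moves the oxygen to C10, and CCl3 becomes C11.
3. C11–C12: CCl3 is reduced to CH2Cl, lithiated, and added to an (R)-aldehyde (C12–C16) made from (R)-methylsuccinic acid; the C12 hydroxyl is then removed.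
4. Ring A closes last: C10 enol triflate, carbonylative coupling (C1 from CO; C2–C4, C18, C19 from α-methyl-γ-butyrolactone), CBS reduction, δ-lactone, then lactone-enolate Ireland–Claisen contraction forming C4–C5 and C1=C10.
5. End game: methyl ester, C15 desilylation, acetylation.

Key step: step 2

Remark: halimane numbering is used for all intermediates; the C4 carboxyl carbon is called C19 and the C4 methyl C18.
Remark: the (S,R,R) phosphoramidite is assumed to select the enone arm that leads to (4S,5R)-4; if the opposite sense is found, the enantiomeric ligand is used and nothing else changes.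
Remark: a CCl3 or CHCl2 group on a quaternary carbon resists hydrolysis to an aldehyde, so C11 is carried as CH2Cl and joined to C12 as a carbanion, not as an aldehyde.
Remark: the configurations created at C5/C10 (steps 3–4) and at C12 (step 11) are drawn as the expected isomer or left open; all are erased later.

**Route**

Step 1
Reactants: 1 p-cresol
Product: 2 4-methyl-4-(trichloromethyl)cyclohexa-2,5-dien-1-one
Conditions: CCl4 (solvent), AlCl3 (2.5 equiv), 0 °C to rt; ice/aq. HCl
Reagents that add atoms: carbon tetrachloride, ClC(Cl)(Cl)Cl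
Why: Zincke–Suhl reaction, in which AlCl3 ionises CCl4 and the trichloromethyl cation attacks the methyl-blocked para position of the aluminium phenoxide, so the ring dearomatises to the 4,4-disubstituted dienone.

Step 2
Reactants: 2 4-methyl-4-(trichloromethyl)cyclohexa-2,5-dien-1-one
Product: 4 (4S,5R)-4,5-dimethyl-4-(trichloromethyl)cyclohex-2-en-1-one, via dimethylaluminium enolate 3 (not isolated)
Conditions: AlMe3 (1.5 equiv), (CuOTf)2·C6H6 (2.5 mol%), (S)-binaphthyl-2,2'-diyl N,N-bis[(R)-1-phenylethyl]phosphoramidite (6 mol%), Et2O, −30 °C; aq. NH4Cl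
Reagents that add atoms: trimethylaluminium, C[Al](C)C
Why: Transmetalation from AlMe3 gives a ligand-bound methylcopper species (monovalent copper) that π-complexes one enone arm, adds at the β-carbon to a trivalent copper enolate and reductively eliminates to form C8–C17, leaving aluminium enolate 3, which is protonated on work-up. The closest known reaction type is the copper-catalysed asymmetric conjugate addition of AlMe3 or dialkylzincs to cyclohexenones and 4,4-disubstituted cyclohexadienones, this dienone included. No ring is closed; one skeletal bond is formed. C8 is set by the chiral ligand, which picks one of the two enantiotopic enone arms, and C9, prochiral in 2, becomes stereogenic by that same choice. Methyl enters anti to the bulky trichloromethyl group on either arm, which puts C17 cis to C20, so arm choice alone decides the enantiomer. The step needs 1,4- over 1,2-addition, secured by the soft copper nucleophile, and mono- over bis-addition, secured by the aluminium enolate persisting until quench.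

Step 3
Reactants: 4 (4S,5R)-4,5-dimethyl-4-(trichloromethyl)cyclohex-2-en-1-one
Product: 5 4,5-dimethyl-5-(trichloromethyl)-7-oxabicyclo[4.1.0]heptan-2-one (epoxide oxygen anti to CCl3; C8 and C9 as in 4)
Conditions: 30% H2O2 (3 equiv), NaOH (cat.), MeOH, 0 °C
Reagents that add atoms: hydrogen peroxide, OO
Why: Weitz–Scheffer nucleophilic epoxidation of the enone, with hydroperoxide expected to add to C10 anti to CCl3; the new C5 and C10 configurations do not matter because both centres are erased later.

Step 4
Reactants: 5 epoxy ketone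
Product: 7 (1S,5R,6S)-5,6-dimethyl-6-(trichloromethyl)cyclohex-2-en-1-ol, via epoxy hydrazone 6 (not isolated)
Conditions: N2H4·H2O (3 equiv), AcOH (cat.), MeOH, 0 °C to rt
Reagents that add atoms: none
Why: Wharton transposition, in which the epoxy hydrazone fragments with loss of N2 to the allylic alcohol, moving oxygen from C6 to C10 with the epoxide C10–O bond retained.

Step 5
Reactants: 7 allylic alcohol
Product: 8 (1S,2S,3R)-2,3-dimethyl-2-(trichloromethyl)cyclohexan-1-ol
Conditions: 2-nitrobenzenesulfonylhydrazide (4 equiv), Et3N, CH2Cl2, rt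
Reagents that add atoms: none
Why: Diimide reduction saturates the cis-disubstituted C5=C6 alkene without touching the C–Cl bonds, which a metal hydrogenation catalyst could hydrogenolyse.

Step 6
Reactants: 8 trichloromethyl carbinol
Product: 10 (1S,2S,3R)-2-(chloromethyl)-2,3-dimethylcyclohexan-1-ol, via dichloromethyl carbinol 9 (not isolated)
Conditions: Bu3SnH (2.2 equiv), AIBN (0.1 equiv), PhH, 80 °C, slow addition
Reagents that add atoms: none
Why: Stepwise radical dechlorination by the tin hydride chain, in which each chlorine abstraction is slower than the one before, so two equivalents should stop at the primary neopentyl chloride.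

Step 7
Reactants: 10 chloromethyl carbinol
Product: 11 (1S,2S,3R)-2-(chloromethyl)-1-(methoxymethoxy)-2,3-dimethylcyclohexane
Conditions: MOMCl (3 equiv), iPr2NEt (4 equiv), Bu4NI (cat.), CH2Cl2, 0 °C to 40 °C
Reagents that add atoms: chloromethyl methyl ether, COCCl
Why: O-Alkylation with the small, reactive chloromethyl ether protects the hindered C10 alcohol as an acetal that withstands reductive lithiation and cannot migrate to a neighbouring alkoxide.

Step 8
Reactants: 12 (R)-methylsuccinic acid
Product: 13 (R)-2-methylbutane-1,4-diol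
Conditions: LiAlH4 (3 equiv), THF, reflux; aq. NaOH work-up
Reagents that add atoms: none
Why: Hydride reduction of both carboxyl groups, during which the future C13 centre sits α to a carboxylate and is not epimerised.

Step 9
Reactants: 13 (R)-2-methylbutane-1,4-diol
Product: 14 (R)-4-(tert-butyldiphenylsilyloxy)-2-methylbutan-1-ol
Conditions: TBDPSCl (0.95 equiv), imidazole, CH2Cl2, −20 °C
Reagents that add atoms: tert-butyl(chloro)diphenylsilane, CC(C)(C)[Si](Cl)(c1ccccc1)c1ccccc1
Why: Silylation with a bulky silyl chloride is faster at the unbranched (future C15) hydroxyl than at the β-branched (future C12) hydroxyl, and the regioisomer and bis-silyl ether are removed by chromatography.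

Step 10
Reactants: 14 mono-silyl ether
Product: 15 (R)-4-(tert-butyldiphenylsilyloxy)-2-methylbutanal
Conditions: Dess–Martin periodinane (1.3 equiv), NaHCO3, CH2Cl2, 0 °C to rt; used at once
Reagents that add atoms: none
Why: Buffered Dess–Martin oxidation gives the α-branched aldehyde without epimerising the future C13 centre.

Step 11
Reactants: 11 MOM-protected neopentyl chloride; 15 (R)-aldehyde
Product: 17 (3R)-5-(tert-butyldiphenylsilyloxy)-1-[(1S,2S,6R)-2-(methoxymethoxy)-1,6-dimethylcyclohexyl]-3-methylpentan-2-ol (both C12 epimers), via neopentyl-type organolithium 16 (not isolated)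
Conditions: lithium 4,4'-di-tert-butylbiphenylide (LiDBB, 2.1 equiv), THF, −78 °C, 20 min; then 15 (1.3 equiv), −78 °C; aq. NH4Cl
Reagents that add atoms: none
Why: Reductive lithiation of the primary chloride by the arene radical anion gives an organolithium without β-hydrogen that undergoes 1,2-addition to the aldehyde to form C11–C12, leaving C13 untouched.

Step 12
Reactants: 17 C12 carbinol
Product: 18 O-(C12) 1H-imidazole-1-carbothioate of 17
Conditions: 1,1'-thiocarbonyldiimidazole (2.5 equiv), DMAP (0.2 equiv), 1,2-dichloroethane, 70 °C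
Reagents that add atoms: 1,1'-thiocarbonyldiimidazole, S=C(n1ccnc1)n1ccnc1
Why: Neutral thioacylation of the secondary alcohol prepares the Barton–McCombie deoxygenation without generating an alkoxide.

Step 13
Reactants: 18 imidazolyl thiocarbonate
Product: 19 tert-butyl{[(3S)-5-[(1S,2S,6R)-2-(methoxymethoxy)-1,6-dimethylcyclohexyl]-3-methylpentyl]oxy}diphenylsilane
Conditions: Bu3SnH (2 equiv), AIBN (0.2 equiv), PhMe, 110 °C
Reagents that add atoms: none
Why: Barton–McCombie deoxygenation releases and reduces the secondary C12 radical, which has no alkene to cyclise onto and does not involve C13.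

Step 14
Reactants: 19 MOM ether
Product: 20 (1S,2S,3R)-2-[(3S)-5-(tert-butyldiphenylsilyloxy)-3-methylpentyl]-2,3-dimethylcyclohexan-1-ol
Conditions: Me2BBr (3 equiv), CH2Cl2, −78 °C; then sat. aq. NaHCO3–THF
Reagents that add atoms: none
Why: Bromoborane-mediated acetal cleavage removes the MOM group at low temperature and leaves the primary TBDPS ether intact.

Step 15
Reactants: 20 C10 alcohol
Product: 21 (2S,3R)-2-[(3S)-5-(tert-butyldiphenylsilyloxy)-3-methylpentyl]-2,3-dimethylcyclohexan-1-one
Conditions: Dess–Martin periodinane (1.5 equiv), NaHCO3, CH2Cl2, rt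
Reagents that add atoms: none
Why: Dess–Martin oxidation of the hindered secondary alcohol gives the C10 ketone and erases the C10 carbinol centre.

Step 16
Reactants: 21 C10 ketone
Product: 23 (5R,6S)-6-[(3S)-5-(tert-butyldiphenylsilyloxy)-3-methylpentyl]-5,6-dimethylcyclohex-1-en-1-yl trifluoromethanesulfonate, via potassium enolate 22 (not isolated)
Conditions: KN(SiMe3)2 (1.2 equiv), THF, −78 °C; then PhNTf2 (1.3 equiv), −78 °C to 0 °C
Reagents that add atoms: N-phenylbis(trifluoromethanesulfonimide), O=S(=O)(N(c1ccccc1)S(=O)(=O)C(F)(F)F)C(F)(F)F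
Why: Enolate O-triflation, regiospecific because C9 is quaternary and the ketone can enolise only toward C5.

Step 17
Reactants: 24 α-methyl-γ-butyrolactone (racemic)
Product: 26 methyl 4-iodo-2-methylbutanoate (racemic), via trimethylsilyl 4-iodo-2-methylbutanoate 25 (not isolated)
Conditions: Me3SiI (1.2 equiv), CH2Cl2, rt; then MeOH, rt
Reagents that add atoms: iodotrimethylsilane, C[Si](C)(C)I; methanol, CO
Why: Silyl iodide ring opening by SN2 attack of iodide at the O–CH2 carbon, then acid-catalysed methanolysis of the silyl ester; the racemic α-centre is erased by enolisation in step 20.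

Step 18
Reactants: 23 enol triflate; 26 methyl 4-iodo-2-methylbutanoate
Product: 28 methyl 5-[(5R,6S)-6-[(3S)-5-(tert-butyldiphenylsilyloxy)-3-methylpentyl]-5,6-dimethylcyclohex-1-en-1-yl]-2-methyl-5-oxopentanoate (both C4 epimers), via alkylzinc iodide 27 (not isolated)
Conditions: 26, Zn dust (activated by BrCH2CH2Br and Me3SiCl), THF, 40 °C; then 23, Pd(PPh3)4 (5 mol%), LiCl (3 equiv), CO (3 atm), THF–NMP, 50 °C
Reagents that add atoms: carbon monoxide, [C-]#[O+]
Why: Carbonylative Negishi coupling, in which oxidative addition of the enol triflate to zerovalent palladium, CO insertion, transmetalation from the ester-tolerant alkylzinc iodide and reductive elimination give the C10–C1(=O)–C2 enone.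

Step 19
Reactants: 28 enone keto ester
Product: 30 (6R)-6-[(5R,6S)-6-[(3S)-5-(tert-butyldiphenylsilyloxy)-3-methylpentyl]-5,6-dimethylcyclohex-1-en-1-yl]-3-methyloxan-2-one (both C4 epimers), via (5R)-hydroxy ester 29 (not isolated)
Conditions: (S)-2-methyl-CBS-oxazaborolidine (0.5 equiv), catecholborane (1.8 equiv), PhMe, −78 °C; work-up; then PPTS (0.1 equiv), PhMe, 60 °C
Reagents that add atoms: none
Why: Corey–Bakshi–Shibata reduction, with the α-substituted cyclohexenyl group as the large substituent, should give the (1R) allylic alcohol under catalyst control, and acid-catalysed transesterification then closes the δ-lactone.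

Step 20
Reactants: 30 (1R)-δ-lactone
Product: 33 (4S,5R,8R,9S,13S)-15-(tert-butyldiphenylsilyloxy)halim-1(10)-en-19-oic acid, via silyl ketene acetal 31 (not isolated), via trimethylsilyl ester 32 (not isolated)
Conditions: LiN(iPr)2 (1.3 equiv), Me3SiCl–Et3N (3 equiv), THF, −78 °C to rt; then PhMe, 110 °C; then 1 M HCl, THF
Reagents that add atoms: none
Why: Ireland–Claisen rearrangement of the lactone silyl ketene acetal (lactone-enolate Claisen ring contraction), in which the C2–C3 tether enforces a boat transition state that bonds C4 to C5 on the ring B face anti to the pseudoaxial C20 methyl, transferring the (1R) centre to (4S,5R) with the carboxyl trans to H5 and forming the C1=C10 alkene.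

Step 21
Reactants: 33 ring A acid
Product: 34 methyl (4S,5R,8R,9S,13S)-15-(tert-butyldiphenylsilyloxy)halim-1(10)-en-19-oate
Conditions: Me3SiCHN2 (2 equiv), PhMe–MeOH (4:1), rt
Reagents that add atoms: (trimethylsilyl)diazomethane, C[Si](C)(C)C=[N+]=[N-]
Why: O-Methylation of the hindered neopentyl acid by the diazoalkane needs no attack at the carbonyl carbon.

Step 22
Reactants: 34 silyl ether methyl ester
Product: 35 methyl (4S,5R,8R,9S,13S)-15-hydroxyhalim-1(10)-en-19-oate
Conditions: Bu4NF (1.5 equiv), THF, rt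
Reagents that add atoms: none
Why: Fluoride cleavage of the Si–O bond, to which the hindered methyl ester and the trisubstituted alkene are inert.

Step 23
Reactants: 35 C15 alcohol
Product: 36 methyl (4S,5R,8R,9S,13S)-15-acetoxyhalim-1(10)-en-19-oate (CNP0151222.1)
Conditions: Ac2O (2 equiv), pyridine, DMAP (cat.), CH2Cl2, rt
Reagents that add atoms: acetic anhydride, CC(=O)OC(C)=O
Why: DMAP-catalysed acylation of the primary C15 alcohol gives the target.

**Compound list**
1 | p-cresol | Cc1ccc(O)cc1 | starting material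
2 | 4-methyl-4-(trichloromethyl)cyclohexa-2,5-dien-1-one | CC1(C=CC(=O)C=C1)C(Cl)(Cl)Cl | intermediate
3 | dimethylaluminium enolate of 4 | C1=C[C@@](C)(C(Cl)(Cl)Cl)[C@H](C)C=C1O[Al](C)C | intermediate
4 | (4S,5R)-4,5-dimethyl-4-(trichloromethyl)cyclohex-2-en-1-one | O=C1C=C[C@@](C)(C(Cl)(Cl)Cl)[C@H](C)C1 | intermediate
5 | 4,5-dimethyl-5-(trichloromethyl)-7-oxabicyclo[4.1.0]heptan-2-one, epoxide anti to CCl3 | O=C1[C@@H]2O[C@@H]2[C@@](C)(C(Cl)(Cl)Cl)[C@H](C)C1 | intermediate
6 | hydrazone of 5 | NN=C1[C@@H]2O[C@@H]2[C@@](C)(C(Cl)(Cl)Cl)[C@H](C)C1 | intermediate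
7 | (1S,5R,6S)-5,6-dimethyl-6-(trichloromethyl)cyclohex-2-en-1-ol | C1=C[C@H](O)[C@@](C)(C(Cl)(Cl)Cl)[C@H](C)C1 | intermediate
8 | (1S,2S,3R)-2,3-dimethyl-2-(trichloromethyl)cyclohexan-1-ol | C1C[C@H](O)[C@@](C)(C(Cl)(Cl)Cl)[C@H](C)C1 | intermediate
9 | 2-(dichloromethyl)-2,3-dimethylcyclohexan-1-ol, configuration as 8 | C1C[C@H](O)[C@@](C)(C(Cl)Cl)[C@H](C)C1 | intermediate
10 | (1S,2S,3R)-2-(chloromethyl)-2,3-dimethylcyclohexan-1-ol | C1C[C@H](O)[C@@](C)(CCl)[C@H](C)C1 | intermediate
11 | (1S,2S,3R)-2-(chloromethyl)-1-(methoxymethoxy)-2,3-dimethylcyclohexane | C1C[C@H](OCOC)[C@@](C)(CCl)[C@H](C)C1 | intermediate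
12 | (R)-methylsuccinic acid | OC(=O)[C@H](C)CC(=O)O | starting material
13 | (R)-2-methylbutane-1,4-diol | OC[C@H](C)CCO | intermediate
14 | (R)-4-(tert-butyldiphenylsilyloxy)-2-methylbutan-1-ol | OC[C@H](C)CCO[Si](c1ccccc1)(c1ccccc1)C(C)(C)C | intermediate
15 | (R)-4-(tert-butyldiphenylsilyloxy)-2-methylbutanal | O=C[C@H](C)CCO[Si](c1ccccc1)(c1ccccc1)C(C)(C)C | intermediate
16 | C11 organolithium from 11 | C1C[C@H](OCOC)[C@@](C)(C[Li])[C@H](C)C1 | intermediate
17 | (3R)-5-(tert-butyldiphenylsilyloxy)-1-[(1S,2S,6R)-2-(methoxymethoxy)-1,6-dimethylcyclohexyl]-3-methylpentan-2-ol, C12 epimers | C1C[C@H](OCOC)[C@@](C)(CC(O)[C@H](C)CCO[Si](c2ccccc2)(c2ccccc2)C(C)(C)C)[C@H](C)C1 | intermediate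
18 | O-(C12) 1H-imidazole-1-carbothioate of 17 | C1C[C@H](OCOC)[C@@](C)(CC(OC(=S)n2ccnc2)[C@H](C)CCO[Si](c2ccccc2)(c2ccccc2)C(C)(C)C)[C@H](C)C1 | intermediate
19 | tert-butyl{[(3S)-5-[(1S,2S,6R)-2-(methoxymethoxy)-1,6-dimethylcyclohexyl]-3-methylpentyl]oxy}diphenylsilane | C1C[C@H](OCOC)[C@@](C)(CC[C@H](C)CCO[Si](c2ccccc2)(c2ccccc2)C(C)(C)C)[C@H](C)C1 | intermediate
20 | (1S,2S,3R)-2-[(3S)-5-(tert-butyldiphenylsilyloxy)-3-methylpentyl]-2,3-dimethylcyclohexan-1-ol | C1C[C@H](O)[C@@](C)(CC[C@H](C)CCO[Si](c2ccccc2)(c2ccccc2)C(C)(C)C)[C@H](C)C1 | intermediate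
21 | (2S,3R)-2-[(3S)-5-(tert-butyldiphenylsilyloxy)-3-methylpentyl]-2,3-dimethylcyclohexan-1-one | O=C1[C@@](C)(CC[C@H](C)CCO[Si](c2ccccc2)(c2ccccc2)C(C)(C)C)[C@H](C)CCC1 | intermediate
22 | potassium C10(C5) enolate of 21 | C1=C(O[K])[C@@](C)(CC[C@H](C)CCO[Si](c2ccccc2)(c2ccccc2)C(C)(C)C)[C@H](C)CC1 | intermediate
23 | (5R,6S)-6-[(3S)-5-(tert-butyldiphenylsilyloxy)-3-methylpentyl]-5,6-dimethylcyclohex-1-en-1-yl trifluoromethanesulfonate | C1=C(OS(=O)(=O)C(F)(F)F)[C@@](C)(CC[C@H](C)CCO[Si](c2ccccc2)(c2ccccc2)C(C)(C)C)[C@H](C)CC1 | intermediate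
24 | α-methyl-γ-butyrolactone (racemic) | CC1CCOC1=O | starting material
25 | trimethylsilyl 4-iodo-2-methylbutanoate (racemic) | CC(CCI)C(=O)O[Si](C)(C)C | intermediate
26 | methyl 4-iodo-2-methylbutanoate (racemic) | COC(=O)C(C)CCI | intermediate
27 | (4-methoxy-3-methyl-4-oxobutyl)zinc iodide | COC(=O)C(C)CC[Zn]I | intermediate
28 | methyl 5-[(5R,6S)-6-[(3S)-5-(tert-butyldiphenylsilyloxy)-3-methylpentyl]-5,6-dimethylcyclohex-1-en-1-yl]-2-methyl-5-oxopentanoate, C4 epimers | C1=C(C(=O)CCC(C)C(=O)OC)[C@@](C)(CC[C@H](C)CCO[Si](c2ccccc2)(c2ccccc2)C(C)(C)C)[C@H](C)CC1 | intermediate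
29 | methyl (5R)-5-hydroxy analogue of 28, C4 epimers | C1=C([C@H](O)CCC(C)C(=O)OC)[C@@](C)(CC[C@H](C)CCO[Si](c2ccccc2)(c2ccccc2)C(C)(C)C)[C@H](C)CC1 | intermediate
30 | (6R)-6-[(5R,6S)-6-[(3S)-5-(tert-butyldiphenylsilyloxy)-3-methylpentyl]-5,6-dimethylcyclohex-1-en-1-yl]-3-methyloxan-2-one, C4 epimers | C1=C([C@H]2CCC(C)C(=O)O2)[C@@](C)(CC[C@H](C)CCO[Si](c3ccccc3)(c3ccccc3)C(C)(C)C)[C@H](C)CC1 | intermediate
31 | trimethylsilyl ketene acetal of 30 | C1=C([C@H]2CCC(C)=C(O[Si](C)(C)C)O2)[C@@](C)(CC[C@H](C)CCO[Si](c3ccccc3)(c3ccccc3)C(C)(C)C)[C@H](C)CC1 | intermediate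
32 | trimethylsilyl ester of 33 | C[Si](C)(C)OC(=O)[C@@]1(C)CCC=C2[C@H]1CC[C@@H](C)[C@]2(C)CC[C@H](C)CCO[Si](c1ccccc1)(c1ccccc1)C(C)(C)C | intermediate
33 | (4S,5R,8R,9S,13S)-15-(tert-butyldiphenylsilyloxy)halim-1(10)-en-19-oic acid | OC(=O)[C@@]1(C)CCC=C2[C@H]1CC[C@@H](C)[C@]2(C)CC[C@H](C)CCO[Si](c1ccccc1)(c1ccccc1)C(C)(C)C | intermediate
34 | methyl (4S,5R,8R,9S,13S)-15-(tert-butyldiphenylsilyloxy)halim-1(10)-en-19-oate | COC(=O)[C@@]1(C)CCC=C2[C@H]1CC[C@@H](C)[C@]2(C)CC[C@H](C)CCO[Si](c1ccccc1)(c1ccccc1)C(C)(C)C | intermediate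
35 | methyl (4S,5R,8R,9S,13S)-15-hydroxyhalim-1(10)-en-19-oate | COC(=O)[C@@]1(C)CCC=C2[C@H]1CC[C@@H](C)[C@]2(C)CC[C@H](C)CCO | intermediate
36 | methyl (4S,5R,8R,9S,13S)-15-acetoxyhalim-1(10)-en-19-oate (CNP0151222.1) | COC(=O)[C@@]1(C)CCC=C2[C@H]1CC[C@@H](C)[C@]2(C)CC[C@H](C)CCOC(C)=O | target

**Count and risks**
Total step count: 23. Longest linear sequence: 19 steps (steps 1–7, 11–16 and 18–23, from p-cresol).

Risk 1, step 20. The boat transition state places the silyloxy-bearing carbon directly under quaternary C9, so the rearrangement may stall and the ketene acetal may decompose or C-silylate instead. The fallback leaves the Claisen logic and builds ring A by cycloaddition. It sets out from 23: Stille coupling with tributyl(vinyl)stannane (Pd(PPh3)4, LiCl, THF, reflux) should give the C10-vinyl diene F1. A Diels–Alder reaction with methyl methacrylate (EtAlCl2, CH2Cl2, −40 °C) should then join C2–C3 and C4–C5, mainly with the ester-bearing carbon next to C5, anti to the C20 methyl and with the ester endo. The C4 epimer and regioisomer would be removed by chromatography. This comes back to the route at 34.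

Risk 2, step 18. At the hindered alkenylpalladium, direct Negishi coupling may outrun CO insertion, giving the alkylated alkene and not the enone. The fallback separates carbonylation from C–C coupling. It sets out from 23: hydroxycarbonylation (Pd(OAc)2, dppf, CO, KOAc, DMSO, 60 °C) should give the cyclohexenecarboxylic acid F2. Oxalyl chloride with catalytic DMF converts it to the acid chloride F3. Pd(PPh3)4-catalysed acylation of zinc reagent 27 with F3 in THF comes back to the route at 28.

Risk 3, step 2. The ligand may discriminate poorly between the two enantiotopic enone arms, leaving material of low enantiomeric purity. The fallback replaces asymmetric catalysis by resolution. It sets out from 2: the same AlMe3 addition with CuBr·SMe2 and no chiral ligand should give the anti adduct as a racemate, that is 4 together with its enantiomer (4R,5S)-4,5-dimethyl-4-(trichloromethyl)cyclohex-2-en-1-one F4. Preparative chromatography on a chiral stationary phase separates the two, and the route is rejoined at 4.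

**Further compounds**
F1 | step 20 | tert-butyl{[(3S)-5-[(1S,6R)-2-ethenyl-1,6-dimethylcyclohex-2-en-1-yl]-3-methylpentyl]oxy}diphenylsilane | C1=C(C=C)[C@@](C)(CC[C@H](C)CCO[Si](c2ccccc2)(c2ccccc2)C(C)(C)C)[C@H](C)CC1
F2 | step 18 | (5R,6S)-6-[(3S)-5-(tert-butyldiphenylsilyloxy)-3-methylpentyl]-5,6-dimethylcyclohex-1-ene-1-carboxylic acid | C1=C(C(=O)O)[C@@](C)(CC[C@H](C)CCO[Si](c2ccccc2)(c2ccccc2)C(C)(C)C)[C@H](C)CC1
F3 | step 18 | (5R,6S)-6-[(3S)-5-(tert-butyldiphenylsilyloxy)-3-methylpentyl]-5,6-dimethylcyclohex-1-ene-1-carbonyl chloride | C1=C(C(=O)Cl)[C@@](C)(CC[C@H](C)CCO[Si](c2ccccc2)(c2ccccc2)C(C)(C)C)[C@H](C)CC1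
F4 | step 2 | (4R,5S)-4,5-dimethyl-4-(trichloromethyl)cyclohex-2-en-1-one | O=C1C=C[C@](C)(C(Cl)(Cl)Cl)[C@@H](C)C1
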